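## Retrosynthetic overview

1. Kurarinone comes from its tris-MOM ether by mild acid; ring C is the only ring built, and it is closed last by a catalytic asymmetric 6-endo oxa-Michael addition of a 2'-hydroxychalcone (sets C2, S).
2. The chalcone comes from a Claisen–Schmidt condensation of an (R)-3-lavandulyl-2-hydroxyacetophenone with 2,4-bis(methoxymethoxy)benzaldehyde (rings A and B are bought as arenes).
3. The lavandulyl group comes from methylenation of an α-branched methyl ketone (isopropenyl from acetyl).
4. That ketone comes from the key step: amine–thiourea enamine catalysis joins 6-methylhept-5-en-2-one, through its internal α-carbon, to an ortho-quinone methide of ring A, forming the ArCH2–C bond and the lavandulyl (R) centre.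
5. The quinone methide precursor comes from ortho-Mannich reaction and N-methylation of 4-O-MOM-protected 2,4-dihydroxy-6-methoxyacetophenone.

Assumptions: 2,4-bis(methoxymethoxy)benzaldehyde is bought (otherwise one step from 2,4-dihydroxybenzaldehyde); steps 3 and 6 are written for the thiourea enantiomer or pseudo-enantiomer that gives the drawn product; the sense of induction of each organocatalyst is checked on the first run; for the prolinol ether of the step 3 fallback it is assigned by analogy, and the enantiomeric catalyst is used if it proves opposite.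

## Route

Step 1
Reactants: 1 1-(2,4-dihydroxy-6-methoxyphenyl)ethan-1-one
Product: 2 1-[2-hydroxy-6-methoxy-4-(methoxymethoxy)phenyl]ethan-1-one
Conditions: MOMCl (1.1 equiv), K2CO3 (1.5 equiv), acetone, 0 °C → rt
Reagents that add atoms: chloromethyl methyl ether (MOMCl), COCCl
Why: Williamson-type O-alkylation (MOM protection) in which the 2-OH is held in a hydrogen bond to the acetyl carbonyl, so only the more acidic 4-OH reacts.

Step 2
Reactants: 2 1-[2-hydroxy-6-methoxy-4-(methoxymethoxy)phenyl]ethan-1-one
Product: 4 [3-acetyl-2-hydroxy-4-methoxy-6-(methoxymethoxy)phenyl]-N,N,N-trimethylmethanaminium iodide, via Mannich base 3 (not isolated)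
Conditions: Me2NH (40% aq., 1.2 equiv), CH2O (37% aq., 1.2 equiv), EtOH, 40 °C; evaporate; MeI (3 equiv), THF, 0 °C → rt, salt filtered off
Reagents that add atoms: formaldehyde, C=O; dimethylamine, CNC; iodomethane, CI
Why: Phenol Mannich reaction followed by Menshutkin N-methylation, in which the hydrogen-bonded iminium ion is delivered to C3, the only carbon ortho to the single free OH, and quaternisation turns the amine into a leaving group that cannot later act as an enamine catalyst.

Step 3
Reactants: 4 [3-acetyl-2-hydroxy-4-methoxy-6-(methoxymethoxy)phenyl]-N,N,N-trimethylmethanaminium iodide; 5 6-methylhept-5-en-2-one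
Product: 8 (3R)-3-{[3-acetyl-2-hydroxy-4-methoxy-6-(methoxymethoxy)phenyl]methyl}-6-methylhept-5-en-2-one, via o-quinone methide 6 (not isolated), via catalyst-bound enamine 7 (not isolated)
Conditions: 5 (5 equiv), 1-(trans-2-aminocyclohexyl)-3-[3,5-bis(trifluoromethyl)phenyl]thiourea (15 mol %; the enantiomer that gives the 3R ketone), PhCO2H (15 mol %), NaHCO3 (1.5 equiv), H2O (5 equiv), CH2Cl2, 0 °C → rt, 4 added in portions
Reagents that add atoms: none
Why: Proposed new method: base releases NMe3 from 4 to give the push–pull o-quinone methide 6 slowly, the primary amine of the catalyst condenses with methyl ketone 5 to the more substituted (Z)-enamine 7 (as primary amine–thioureas do in their known internal-carbon Michael additions of alkyl methyl ketones to nitroalkenes), and the thiourea hydrogen-bonds the quinone methide carbonyl so that its exocyclic CH2 is delivered to the Si face of enamine carbon C3, which after re-aromatisation and hydrolysis gives the (3R)-ketone, the later lavandulyl C2; the closest known reaction types are the aminocatalytic enamine additions (formal [4+2]) of aldehydes to in situ o-quinone methides and the primary amine–thiourea ketone/nitroalkene Michael addition, whereas an acyclic ketone reacting at its internal carbon with a methide-unsubstituted o-quinone methide to set only the α-centre has not been shown; the α-branched product re-forms an enamine only slowly and is partly masked as its 2-chromanol hemiketal, which guards against racemisation.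

Step 4
Reactants: 8 (3R)-3-{[3-acetyl-2-hydroxy-4-methoxy-6-(methoxymethoxy)phenyl]methyl}-6-methylhept-5-en-2-one
Product: 9 1-{2-hydroxy-6-methoxy-4-(methoxymethoxy)-3-[(2R)-5-methyl-2-(prop-1-en-2-yl)hex-4-en-1-yl]phenyl}ethan-1-one
Conditions: Zn, CH2Br2, TiCl4, THF (reagent pre-formed at 0 °C, 4 equiv); 8 in CH2Cl2, 0 °C → rt; aq. NaHCO3 work-up
Reagents that add atoms: dibromomethane, BrCBr
Why: Takai–Lombardo methylenation, whose non-basic zinc/titanium methylene reagent converts the aliphatic methyl ketone into the isopropenyl group without enolisation (the α-centre keeps its R configuration), while the di-ortho-substituted, phenoxide-chelated aryl ketone is too hindered and electron-rich to react.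

Step 5
Reactants: 9 1-{2-hydroxy-6-methoxy-4-(methoxymethoxy)-3-[(2R)-5-methyl-2-(prop-1-en-2-yl)hex-4-en-1-yl]phenyl}ethan-1-one; 10 2,4-bis(methoxymethoxy)benzaldehyde
Product: 11 (2E)-3-[2,4-bis(methoxymethoxy)phenyl]-1-{2-hydroxy-6-methoxy-4-(methoxymethoxy)-3-[(2R)-5-methyl-2-(prop-1-en-2-yl)hex-4-en-1-yl]phenyl}prop-2-en-1-one
Conditions: 10 (1.2 equiv), KOH (50% aq.), EtOH, rt, 36 h; sat. NH4Cl work-up
Reagents that add atoms: none
Why: Claisen–Schmidt condensation in which the acetyl enolate adds to the non-enolisable aldehyde and E1cB loss of water gives the (E)-enone, the strongly basic medium keeping the chalcone open as its 2'-phenoxide and the lavandulyl centre having no acidic hydrogen.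

Step 6
Reactants: 11 (2E)-3-[2,4-bis(methoxymethoxy)phenyl]-1-{2-hydroxy-6-methoxy-4-(methoxymethoxy)-3-[(2R)-5-methyl-2-(prop-1-en-2-yl)hex-4-en-1-yl]phenyl}prop-2-en-1-one
Product: 12 (2S)-2-[2,4-bis(methoxymethoxy)phenyl]-5-methoxy-7-(methoxymethoxy)-8-[(2R)-5-methyl-2-(prop-1-en-2-yl)hex-4-en-1-yl]-2,3-dihydro-4H-chromen-4-one
Conditions: 1-[3,5-bis(trifluoromethyl)phenyl]-3-(9-epi-6'-methoxycinchonan-9-yl)thiourea (quinine- or quinidine-derived, 10 mol %; the pseudo-enantiomer that gives 2S), toluene, 0 °C → rt
Reagents that add atoms: none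
Why: Organocatalytic asymmetric intramolecular oxa-Michael addition (6-endo-trig) in which the quinuclidine activates the only free phenol, the thiourea binds the enone carbonyl and the oxygen adds to the Si face of C-β to give 2S under catalyst control, the 6'-methoxy group making ring closure strongly downhill and the product having no free phenol to re-open.

Step 7
Reactants: 12 (2S)-2-[2,4-bis(methoxymethoxy)phenyl]-5-methoxy-7-(methoxymethoxy)-8-[(2R)-5-methyl-2-(prop-1-en-2-yl)hex-4-en-1-yl]-2,3-dihydro-4H-chromen-4-one
Product: 13 kurarinone, (2S)-2-(2,4-dihydroxyphenyl)-7-hydroxy-5-methoxy-8-[(2R)-5-methyl-2-(prop-1-en-2-yl)hex-4-en-1-yl]-2,3-dihydro-4H-chromen-4-one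
Conditions: HCl (1.5 M in MeOH), 25–35 °C, stopped at full conversion
Reagents that add atoms: none
Why: Acid-catalysed acetal cleavage (MOM deprotection by transacetalisation with methanol) of the three aryl MOM ethers under conditions used for prenylated flavonoids, mild enough to leave both olefins, the 5-OMe group and both stereocentres untouched.

## Compound list

1 | 1-(2,4-dihydroxy-6-methoxyphenyl)ethan-1-one (2',4'-dihydroxy-6'-methoxyacetophenone) | CC(=O)c1c(O)cc(O)cc1OC | starting material
2 | 1-[2-hydroxy-6-methoxy-4-(methoxymethoxy)phenyl]ethan-1-one | CC(=O)c1c(O)cc(OCOC)cc1OC | intermediate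
3 | 1-{3-[(dimethylamino)methyl]-2-hydroxy-6-methoxy-4-(methoxymethoxy)phenyl}ethan-1-one (Mannich base, not isolated) | CC(=O)c1c(O)c(CN(C)C)c(OCOC)cc1OC | intermediate
4 | [3-acetyl-2-hydroxy-4-methoxy-6-(methoxymethoxy)phenyl]-N,N,N-trimethylmethanaminium iodide | CC(=O)c1c(O)c(C[N+](C)(C)C)c(OCOC)cc1OC.[I-] | intermediate
5 | 6-methylhept-5-en-2-one (sulcatone) | CC(=O)CCC=C(C)C | starting material
6 | 2-acetyl-3-methoxy-5-(methoxymethoxy)-6-methylidenecyclohexa-2,4-dien-1-one (o-quinone methide, not isolated) | CC(=O)C1=C(OC)C=C(OCOC)C(=C)C1=O | intermediate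
7 | 1-[trans-2-{[(2Z)-6-methylhepta-2,5-dien-2-yl]amino}cyclohexyl]-3-[3,5-bis(trifluoromethyl)phenyl]thiourea (catalyst-bound enamine of 5, not isolated; drawn without showing the hand of the catalyst) | C/C(NC1CCCCC1NC(=S)Nc1cc(C(F)(F)F)cc(C(F)(F)F)c1)=C/CC=C(C)C | intermediate
8 | (3R)-3-{[3-acetyl-2-hydroxy-4-methoxy-6-(methoxymethoxy)phenyl]methyl}-6-methylhept-5-en-2-one (open keto-phenol form; ring-chain tautomer is the 2-chromanol hemiketal) | CC(=O)[C@H](CC=C(C)C)Cc1c(O)c(C(C)=O)c(OC)cc1OCOC | intermediate
9 | 1-{2-hydroxy-6-methoxy-4-(methoxymethoxy)-3-[(2R)-5-methyl-2-(prop-1-en-2-yl)hex-4-en-1-yl]phenyl}ethan-1-one | C=C(C)[C@H](CC=C(C)C)Cc1c(O)c(C(C)=O)c(OC)cc1OCOC | intermediate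
10 | 2,4-bis(methoxymethoxy)benzaldehyde | O=Cc1ccc(OCOC)cc1OCOC | starting material
11 | (2E)-3-[2,4-bis(methoxymethoxy)phenyl]-1-{2-hydroxy-6-methoxy-4-(methoxymethoxy)-3-[(2R)-5-methyl-2-(prop-1-en-2-yl)hex-4-en-1-yl]phenyl}prop-2-en-1-one | C=C(C)[C@H](CC=C(C)C)Cc1c(O)c(C(=O)/C=C/c2ccc(OCOC)cc2OCOC)c(OC)cc1OCOC | intermediate
12 | (2S)-2-[2,4-bis(methoxymethoxy)phenyl]-5-methoxy-7-(methoxymethoxy)-8-[(2R)-5-methyl-2-(prop-1-en-2-yl)hex-4-en-1-yl]-2,3-dihydro-4H-chromen-4-one | C=C(C)[C@H](CC=C(C)C)Cc1c(OCOC)cc(OC)c2c1O[C@H](c1ccc(OCOC)cc1OCOC)CC2=O | intermediate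
13 | kurarinone, (2S)-2-(2,4-dihydroxyphenyl)-7-hydroxy-5-methoxy-8-[(2R)-5-methyl-2-(prop-1-en-2-yl)hex-4-en-1-yl]-2,3-dihydro-4H-chromen-4-one | C=C(C)[C@H](CC=C(C)C)Cc1c(O)cc(OC)c2c1O[C@H](c1ccc(O)cc1O)CC2=O | target

## Step count and risk

Total steps: 7. Longest linear sequence: 7 steps (1 → 13); 5 and 10 are bought and enter at steps 3 and 5. The two stereocentres are set independently under catalyst control, so the minor enantiomer from either step ends up as a diastereomer of 13, not as its enantiomer.

The three steps most likely to fail: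

**Step 3 (proposed new method).** The risks are N-benzylation of the primary amine catalyst by 6, oligomerisation of 6, attack through the methyl side of 5, and low enantioselectivity at a centre that is set on the nucleophile alone. The fallback sets out from 4 and comes back at 8, and uses known secondary-amine enamine chemistry with an aldehyde in place of the ketone. Compound 4 is treated with 5-methylhex-4-enal (3 equiv), (S)-α,α-diphenylprolinol trimethylsilyl ether (20 mol %), PhCO2H (20 mol %) and NaHCO3 in CH2Cl2 at 0 °C. This is the known formal [4+2] addition of an aldehyde enamine to an o-quinone methide made in the flask, with the electrophile entering anti to the diarylmethyl group. It gives (2R)-2-{[3-acetyl-2-hydroxy-4-methoxy-6-(methoxymethoxy)phenyl]methyl}-5-methylhex-4-enal F1, held mainly as its 2-chromanol lactol. MeTi(OiPr)3 in THF at −40 °C then adds to the aldehyde only and gives (3R)-3-{[3-acetyl-2-hydroxy-4-methoxy-6-(methoxymethoxy)phenyl]methyl}-6-methylhept-5-en-2-ol F2 as a mixture of carbinol epimers. Dess–Martin periodinane with NaHCO3 in CH2Cl2 oxidises F2 to ketone 8. This costs two extra steps and keeps the same electrophile.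

**Step 4.** The risks are partial attack on the aryl ketone, loss of a MOM group to Lewis acid, and epimerisation of the α-centre if the reagent is not clean. The fallback sets out from 8 and comes back at 9, and is a Peterson olefination through a non-basic organocerium. Me3SiCH2MgCl with CeCl3 in THF at −78 °C adds to the aliphatic ketone without enolisation and gives (3R)-3-{[3-acetyl-2-hydroxy-4-methoxy-6-(methoxymethoxy)phenyl]methyl}-2,6-dimethyl-1-(trimethylsilyl)hept-5-en-2-ol F3 as carbinol epimers. Once this addition has taken place the stereocentre is no longer α to a carbonyl. KH in THF at 0 °C → rt then brings about syn-elimination and gives 9.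

**Step 6.** Organocatalytic cyclisation of unactivated 2'-hydroxychalcones is known but has given only moderate enantioselectivity, and a poor ratio here would leave C2 epimers that are hard to separate. The fallback sets out from 11 and comes back at 12, and replaces asymmetric ring closure by a catalyst-controlled kinetic resolution. NaOAc in EtOH at reflux closes the ring without control and gives about a 1:1 mixture of 12 and its C2 epimer (2R)-2-[2,4-bis(methoxymethoxy)phenyl]-5-methoxy-7-(methoxymethoxy)-8-[(2R)-5-methyl-2-(prop-1-en-2-yl)hex-4-en-1-yl]-2,3-dihydro-4H-chromen-4-one F4. Asymmetric transfer hydrogenation with Cp*RhCl[(R,R)-TsDPEN] (1 mol %) and HCO2H/Et3N in EtOAc at rt follows; this catalyst forms 4R carbinols and so should reduce only the 2R epimer. That epimer is converted to the cis-flavanol (2R,4R)-2-[2,4-bis(methoxymethoxy)phenyl]-5-methoxy-7-(methoxymethoxy)-8-[(2R)-5-methyl-2-(prop-1-en-2-yl)hex-4-en-1-yl]-3,4-dihydro-2H-chromen-4-ol F5. The olefins and MOM ethers are inert, and unreacted 12 is separated from the much more polar alcohol by chromatography (at most half of the material is recovered as 12).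

Further compounds

F1 | step 3 | (2R)-2-{[3-acetyl-2-hydroxy-4-methoxy-6-(methoxymethoxy)phenyl]methyl}-5-methylhex-4-enal | O=C[C@H](CC=C(C)C)Cc1c(O)c(C(C)=O)c(OC)cc1OCOC
F2 | step 3 | (3R)-3-{[3-acetyl-2-hydroxy-4-methoxy-6-(methoxymethoxy)phenyl]methyl}-6-methylhept-5-en-2-ol (C2 epimers) | CC(O)[C@H](CC=C(C)C)Cc1c(O)c(C(C)=O)c(OC)cc1OCOC
F3 | step 4 | (3R)-3-{[3-acetyl-2-hydroxy-4-methoxy-6-(methoxymethoxy)phenyl]methyl}-2,6-dimethyl-1-(trimethylsilyl)hept-5-en-2-ol (C2 epimers) | C[Si](C)(C)CC(C)(O)[C@H](CC=C(C)C)Cc1c(O)c(C(C)=O)c(OC)cc1OCOC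
F4 | step 6 | (2R)-2-[2,4-bis(methoxymethoxy)phenyl]-5-methoxy-7-(methoxymethoxy)-8-[(2R)-5-methyl-2-(prop-1-en-2-yl)hex-4-en-1-yl]-2,3-dihydro-4H-chromen-4-one | C=C(C)[C@H](CC=C(C)C)Cc1c(OCOC)cc(OC)c2c1O[C@@H](c1ccc(OCOC)cc1OCOC)CC2=O
F5 | step 6 | (2R,4R)-2-[2,4-bis(methoxymethoxy)phenyl]-5-methoxy-7-(methoxymethoxy)-8-[(2R)-5-methyl-2-(prop-1-en-2-yl)hex-4-en-1-yl]-3,4-dihydro-2H-chromen-4-ol | C=C(C)[C@H](CC=C(C)C)Cc1c(OCOC)cc(OC)c2c1O[C@@H](c1ccc(OCOC)cc1OCOC)C[C@H]2O
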